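## Structural features

The target is made of two C10 units: a 1,2,3,4-tetrahydronaphthalen-1-ol (ring A, the methoxy-bearing benzene ring, fused to the saturated ring B) and a 4-hydroxy-5-methoxynaphthalene (rings C and D), joined by one bond from C4 of ring B to C1′ of ring C. Ring B holds both stereocentres, the secondary benzylic carbinol C1 (S) and the doubly benzylic methine C4 (S). They are not neighbours: they stand 1,4 to each other across the methylene carbons C2 and C3, with hydroxyl and aryl group cis. C4 lies peri to the C5 methoxy group of ring A and its naphthyl substituent has a peri hydrogen of its own, so the C4–C1′ bond is the most crowded place in the molecule, and C8a, which carries C1, is meta to the methoxy group, so an electrophilic closure of ring B there would have to compete with attack on the far more electron-rich naphthol ring. The fragile groups are the benzylic alcohol (acid ionises it, and loss of water leads on to a naphthalene), the electron-rich peri-methoxy naphthol (oxidised by air and by most oxidants) and the C4–H bond. The real difficulty is twofold: placing oxygen at C1 and aryl at C4 in the right sense relative to the single methoxy group of ring A, and reaching one enantiomer of two stereocentres that are too far apart for simple relay. The key step uses the fact that C1 and C4 are bonded to the adjacent ring-A carbons C8a and C4a while C1 carries oxygen: if that oxygen is tied to C4 as well, rings A and B become a 7-oxabenzonorbornene, the cycloadduct of an aryne (C4a and C8a) and a 2-arylfuran (C1, C2, C3, C4 and the oxygen).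

## Logic of the disconnections

15 back to 14. The acyl–oxygen bond on ring C is cut, which in the backward sense adds a protecting group. The free naphthol would not survive an oxidant and would add to an aryne, so it is masked from an early stage. The gain is that every earlier intermediate is air-stable and has one nucleophilic site fewer. The demand on the forward step is removal without acid, because of the benzylic carbinol.

14 back to 13. The C1–H bond is cut. A carbinol next to an arene can be set by reagent-controlled hydride addition, whatever the configuration at C4. The gain is one stereocentre fewer: 13 has only C4 and may be racemic. The demand is that the catalyst overrides any bias from the remote C4 centre in both enantiomers of 13, and that the trans diastereomer formed from the other enantiomer of 13 can be separated from 14. At most half of 13 can end as 14.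

13 back to 12. No skeletal bond is cut; C1 is returned from the ketone to the alcohol level. The bridge opening delivers the alcohol as a mixture of diastereomers, and the oxidation erases C1 so that the mixture converges. The demand is an oxidant that leaves the pivalate and the electron-rich arenes alone.

12 back to 10 (through 11). The C4–H bond is cut and C4 is reconnected to the C1 oxygen, which gives the C1–O–C4 bridge. The 1,4-relationship of oxygen and aryl thereby becomes a cyclic ether whose two C–O bonds differ greatly in ease of ionisation. The gain is that ring B becomes part of a bicycle that is a cycloadduct. The demand is that only the C4–O bond breaks in the forward step, and that the cation takes up hydride faster than it loses a proton.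

10 back to 9. The C2=C3 double bond is put back. It is the trace of the furan diene. The forward step must saturate it without hydrogenolysis, and must do so before any acid is used, since 9 would aromatise to a naphthol.

9 back to 6 and 8 (8 from 7). The bonds C1–C8a and C4–C4a are cut. They join ring B to adjacent carbons of ring A, which is the pattern of an aryne cycloaddition. The gain is two rings, two bonds and the whole carbon skeleton in one step from two pieces of similar size, with the aryl group placed ortho to methoxy without electrophilic substitution. The demand is regioselectivity, and the acceptance that 9 is racemic.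

6 back to 4 and 5. The bond between C1′ of ring C and the furan is cut as a cross-coupling of two sp2 carbons. The gain is that the furan comes from a purchased boronic acid. The demand is a coupling that is faster than protodeboronation of 5 and a base that spares the ester.

4 back to 3, 2 and 1. The O–acyl, C–Br and O–CH3 bonds are cut in that order. This differentiates the two oxygens of symmetric 1 and uses the free hydroxyl to direct the halogen to its para position before it is masked. The demands are mono-alkylation of 1, para-selective bromination of 2, and keeping this order of events.

## Other disconnections considered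

Alternative 1: The cut is at C1–C2 and C1–C8a, so that C1 becomes a one-carbon unit, carbon monoxide A3. The precursor would be the (S)-configured aryl bromide A2, which carries the vinyl group, the naphthyl group and the 2-bromo-6-methoxyphenyl group on the future C4. In the forward sense the vinyl group of A2 would be hydroborated with a hindered dialkylborane. PdCl2(dppf) would then insert into the C8a–Br bond, take up A3, accept the alkyl group from boron and close the tetralone A1.
- In its favour: C4 is set before the ring closes, so no material would be lost in a resolution; on this point it is better than the chosen plan. The bromine fixes the regiochemistry on ring A without any reliance on aryne polarisation, which is also better. A1 is at the ketone level like 13, but as one enantiomer, so the reduction only has to control C1.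
- Against it: direct coupling without uptake of A3 would close a five-membered ring and is a real competitor. Oxidative addition into a doubly ortho-substituted aryl bromide is slow. A2 itself contains the hard problem, a stereocentre carrying two hindered aryl groups and a vinyl group, which would probably need an asymmetric allylic arylation with little precedent for such partners.
- Comparison: both plans close ring B onto ring A. The chosen plan forms both bonds to ring A at once in a pericyclic step and reaches the skeleton in fewer steps, but pays with half the material. Alternative 1 is longer before its key step and wastes nothing after it.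

Alternative 2: The cut is at C4a–C8a and C5–C6; ring A is built from nothing. The precursor would be the open-chain furan-yne A5, with both stereocentres in place. AuCl3 (trivalent gold) would activate the terminal alkyne. Attack of the furan and reorganisation through carbenoid and arene oxide stages would turn the two alkyne carbons and the four furan carbons into the phenol A4, with the hydroxyl at C5. O-Methylation and two silyl removals would follow.
- In its favour: the peri relationship of the C4 aryl group and the C5 oxygen is fixed by the tether, with no regiochemical question; this is better than the chosen plan. Both stereocentres would come from independent asymmetric steps, with no resolution, which is also better. As an isomerisation it equals the cycloaddition in atom economy.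
- Against it: a four-carbon, all-carbon tether that closes a six-membered carbocycle goes beyond the short heteroatom tethers on which this reaction type is most secure. The furylic silyl ether at C1 and the propargylic, naphthyl-bearing C4–H are both easily ionised by a hard Lewis acid. The electron-rich naphthalene could compete for the activated alkyne. A5 needs a chain assembly with two enantioselective steps, and three steps remain after A4.
- Comparison: on structure it solves the crowding more cleanly. On mechanism it rests on a longer cascade with more ways to fail than a single [4+2] addition. On step economy it is clearly longer than the ten steps proposed here.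

Alternative 3: The cut is at C4a′–C5′ and C8′–C8a′; ring D of the naphthol is built last. The diene A8 would add across one enone of the para-quinol silyl ether A7, with the ketene acetal carbon bonding next to the carbonyl. Mild acid would then expel the silyloxy group and one methoxy group and aromatise both rings to A6. Desilylation would give the target.
- In its favour: the sensitive naphthol appears only at the end and needs no protecting group, which is better than the chosen plan. The position of the ring-D methoxy group is dictated by a strongly polarised diene, at least as reliable as the aryne polarisation relied on here. Both enone arms of A7 lead to the same arene, so the key step needs no facial or site selectivity; the plans are equal on that count.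
- Against it: the reacting enone carbon is next to a quaternary carbon that carries the bulky tetralin unit. A para-quinol with a secondary benzylic substituent is prone to dienone–phenol rearrangement under the acid needed for aromatisation. A8 is sensitive to acid and heat. The disconnection also leaves the real problem untouched: the C4–aryl bond peri to methoxy and both stereocentres must still be made for the phenol from which A7 derives, and a dearomatising oxidation is added.
- Comparison: on structure it simplifies the wrong half of the molecule. On mechanism its cycloaddition is as well founded as the one chosen. On step economy it is longer, because ring B with its stereocentres still needs its own synthesis.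

Key step: step 5

Remark on the chemistry: the target is read as the cis-(1S,4S) isomer (C1 hydroxyl and C4 aryl on the same face); the pivalate serves as the naphthol mask, the bridge is opened by ionic hydrogenation rather than over a heterogeneous catalyst so that cation stability decides which C–O bond breaks, and the atoms carry the numbering of the target tetralin throughout the discussion.

## Route

Step 1
Reactants: 1 naphthalene-1,8-diol
Product: 2 8-methoxynaphthalen-1-ol
Conditions: MeI (1.05 equiv), K2CO3 (1.1 equiv), acetone, rt → 40 °C
Reagents that add atoms: iodomethane, CI
Why: Williamson ether synthesis; after the first methylation the remaining hydroxyl is held in a strong hydrogen bond to the peri methoxy group and is much less reactive, so one equivalent of MeI should stop at the mono-ether.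

Step 2
Reactants: 2 8-methoxynaphthalen-1-ol
Product: 3 4-bromo-8-methoxynaphthalen-1-ol
Conditions: NBS (1.0 equiv), MeCN, −20 → 0 °C, dark
Reagents that add atoms: N-bromosuccinimide, O=C1CCC(=O)N1Br
Why: Electrophilic aromatic bromination; the hydrogen-bond-donating hydroxyl is the stronger activator and should direct NBS to its para position C4 in a polar solvent at low temperature, with the ortho position as the minor competitor.

Step 3
Reactants: 3 4-bromo-8-methoxynaphthalen-1-ol
Product: 4 4-bromo-8-methoxynaphthalen-1-yl pivalate
Conditions: PivCl (1.3 equiv), Et3N, DMAP (0.1 equiv), CH2Cl2, 0 °C → rt
Reagents that add atoms: pivaloyl chloride, CC(C)(C)C(Cl)=O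
Why: DMAP-catalysed acylation; the pivalate keeps the naphthol from adding to the aryne, is stable to fluoride, hydrogenation, Lewis acid and cold borane, and can be removed at the end without acid.

Step 4
Reactants: 4 4-bromo-8-methoxynaphthalen-1-yl pivalate; 5 furan-2-ylboronic acid
Product: 6 4-(furan-2-yl)-8-methoxynaphthalen-1-yl pivalate
Conditions: 5 (2.0 equiv, in portions), Pd(OAc)2 (3 mol%), SPhos (6 mol%), K3PO4, THF/H2O, 40 °C
Reagents that add atoms: none
Why: Suzuki–Miyaura coupling; the bulky electron-rich biarylphosphine makes oxidative addition and transmetalation fast at mild temperature, so coupling should outrun protodeboronation of 5, and the phosphate base spares the hindered ester.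

Step 5
Reactants: 6 4-(furan-2-yl)-8-methoxynaphthalen-1-yl pivalate; 7 3-methoxy-2-(trimethylsilyl)phenyl trifluoromethanesulfonate
Product: 9 racemic 8-methoxy-4-(8-methoxy-1,4-dihydro-1,4-epoxynaphthalen-1-yl)naphthalen-1-yl pivalate, via 3-methoxybenzyne 8 (not isolated)
Conditions: CsF (4 equiv), MeCN, rt; 7 (1.8 equiv) added over 4 h
Reagents that add atoms: none
Why: Fluoride attacks the silicon of 7 and the aryl anion expels triflate, so that 8 forms slowly and is trapped at once by the furan ring of 6 in a concerted but asynchronous [4+2] cycloaddition. The closest known reaction type is the Diels–Alder reaction of arynes from 2-silylaryl triflates with 2-substituted furans. Both new bonds (C1–C8a and C4–C4a) form in this one cycloaddition, which closes the six-membered carbocycle ring B and at the same time makes the furan oxygen the C1–O–C4 bridge, that is the five-membered oxygen ring, by suprafacial addition across the furan termini. The two bridgehead stereocentres C1 and C4 have only one possible relative configuration, fixed by the geometry of the bridge; nothing controls the absolute sense and 9 is racemic. The selectivity needed is regiochemical: the aryl-bearing furan carbon must bond to the aryne carbon next to the methoxy group. Two features secure it: the inductively withdrawing methoxy group distorts 8 so that the aryne carbon meta to it is the more electrophilic, and the unsubstituted furan carbon is the more nucleophilic terminus because positive charge developing on the other terminus is stabilised by the naphthyl group. Steric repulsion between the naphthyl group and the methoxy group works against this, so the regioisomer is expected as a by-product to be removed by chromatography. The pivalate keeps the naphthol oxygen from adding to 8, and the naphthalene rings are too aromatic to compete as dienes at room temperature.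

Step 6
Reactants: 9 racemic 8-methoxy-4-(8-methoxy-1,4-dihydro-1,4-epoxynaphthalen-1-yl)naphthalen-1-yl pivalate
Product: 10 racemic 8-methoxy-4-(8-methoxy-1,2,3,4-tetrahydro-1,4-epoxynaphthalen-1-yl)naphthalen-1-yl pivalate
Conditions: H2 (1 atm), 5% Pd/C, EtOAc, Et3N (trace), rt
Reagents that add atoms: none
Why: Heterogeneous catalytic hydrogenation; the strained cis-alkene of the oxabicycle should be reduced far faster than the hindered benzylic C–O bonds or the arenes under neutral, amine-buffered conditions, and removing it closes the acid-induced path to a naphthol; no stereocentre is made or lost.

Step 7
Reactants: 10 racemic 8-methoxy-4-(8-methoxy-1,2,3,4-tetrahydro-1,4-epoxynaphthalen-1-yl)naphthalen-1-yl pivalate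
Product: 12 racemic 4-(4-hydroxy-8-methoxy-1,2,3,4-tetrahydronaphthalen-1-yl)-8-methoxynaphthalen-1-yl pivalate (cis/trans mixture), via triethylsilyl ether 11 (not isolated)
Conditions: Et3SiH (3 equiv), Et3SiOTf (0.2 equiv), CH2Cl2, −78 → −40 °C; then 1 M aq. HCl, THF, 0 °C
Reagents that add atoms: none
Why: Ionic hydrogenation (silane and Lewis acid cleavage of a benzylic ether); silylation of the bridge oxygen leads to ionisation at C4 only, because that carbon alone gives a tertiary, doubly benzylic cation, and Et3SiH reduces this cation while regenerating the silyl cation that carries the chain. The new C4–H centre is expected to form without useful selectivity, which is harmless because C1 is oxidised next; dilute acid then frees the alcohol from 11.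

Step 8
Reactants: 12 racemic 4-(4-hydroxy-8-methoxy-1,2,3,4-tetrahydronaphthalen-1-yl)-8-methoxynaphthalen-1-yl pivalate (cis/trans mixture)
Product: 13 racemic 8-methoxy-4-(8-methoxy-4-oxo-1,2,3,4-tetrahydronaphthalen-1-yl)naphthalen-1-yl pivalate
Conditions: DMP (1.3 equiv), NaHCO3, CH2Cl2, 0 °C → rt
Reagents that add atoms: none
Why: Dess–Martin oxidation of a secondary benzylic alcohol; both diastereomers of 12 converge on one racemic ketone with C4 as its only stereocentre, and the buffered neutral conditions should leave the pivalate and the electron-rich arenes untouched.

Step 9
Reactants: 13 racemic 8-methoxy-4-(8-methoxy-4-oxo-1,2,3,4-tetrahydronaphthalen-1-yl)naphthalen-1-yl pivalate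
Product: 14 4-[(1S,4S)-4-hydroxy-8-methoxy-1,2,3,4-tetrahydronaphthalen-1-yl]-8-methoxynaphthalen-1-yl pivalate (cis)
Conditions: (R)-2-methyl-CBS-oxazaborolidine (0.3 equiv), BH3·SMe2 (1.0 equiv), THF, −20 °C, slow addition of 13; MeOH quench; SiO2 chromatography
Reagents that add atoms: none
Why: Corey–Bakshi–Shibata reduction used as a divergent reaction on a racemate, a reaction type established for 4-aryl-1-tetralones; the (R)-oxazaborolidine should deliver hydride to the same carbonyl face in both enantiomers (ring-A carbon C8a as the large group, C2 methylene as the small one) and so set the carbinol carbon as S by catalyst control. The (4S)-ketone then gives cis 14, while the (4R)-ketone gives the trans diastereomer (carbinol carbon S, aryl-bearing carbon R), which should separate from 14 on silica and is discarded.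

Step 10
Reactants: 14 4-[(1S,4S)-4-hydroxy-8-methoxy-1,2,3,4-tetrahydronaphthalen-1-yl]-8-methoxynaphthalen-1-yl pivalate
Product: 15 4-[(1S,4S)-4-hydroxy-8-methoxy-1,2,3,4-tetrahydronaphthalen-1-yl]-8-methoxynaphthalen-1-ol
Conditions: LiAlH4 (3 equiv), THF, 0 °C; aq. potassium sodium tartrate work-up under argon
Reagents that add atoms: none
Why: Reductive cleavage of an aryl ester by hydride; no acid is involved, so the benzylic carbinol and both stereocentres should be untouched, and the work-up under inert gas protects the liberated naphthol from air.

## Compound list

1 | naphthalene-1,8-diol | Oc1cccc2cccc(O)c12 | starting material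
2 | 8-methoxynaphthalen-1-ol | COc1cccc2cccc(O)c12 | intermediate
3 | 4-bromo-8-methoxynaphthalen-1-ol | COc1cccc2c(Br)ccc(O)c12 | intermediate
4 | 4-bromo-8-methoxynaphthalen-1-yl pivalate | COc1cccc2c(Br)ccc(OC(=O)C(C)(C)C)c12 | intermediate
5 | furan-2-ylboronic acid | OB(O)c1ccco1 | starting material
6 | 4-(furan-2-yl)-8-methoxynaphthalen-1-yl pivalate | CC(C)(C)C(=O)Oc1ccc(-c2ccco2)c2cccc(OC)c12 | intermediate
7 | 3-methoxy-2-(trimethylsilyl)phenyl trifluoromethanesulfonate | COc1cccc(OS(=O)(=O)C(F)(F)F)c1[Si](C)(C)C | starting material
8 | 3-methoxybenzyne (1-methoxy-2,3-didehydrobenzene) | COC1=CC=CC#C1 | intermediate (not isolated)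
9 | racemic 8-methoxy-4-(8-methoxy-1,4-dihydro-1,4-epoxynaphthalen-1-yl)naphthalen-1-yl pivalate (one enantiomer drawn; aryl bridgehead next to the methoxy-bearing carbon) | COc1cccc2c1[C@@]1(c3ccc(OC(=O)C(C)(C)C)c4c(OC)cccc34)O[C@@H]2C=C1 | intermediate
10 | racemic 8-methoxy-4-(8-methoxy-1,2,3,4-tetrahydro-1,4-epoxynaphthalen-1-yl)naphthalen-1-yl pivalate (one enantiomer drawn) | COc1cccc2c1[C@@]1(c3ccc(OC(=O)C(C)(C)C)c4c(OC)cccc34)O[C@@H]2CC1 | intermediate
11 | racemic 8-methoxy-4-[8-methoxy-4-(triethylsilyloxy)-1,2,3,4-tetrahydronaphthalen-1-yl]naphthalen-1-yl pivalate (cis/trans mixture) | COc1cccc2c1C(c1ccc(OC(=O)C(C)(C)C)c3c(OC)cccc13)CCC2O[Si](CC)(CC)CC | intermediate (not isolated)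
12 | racemic 4-(4-hydroxy-8-methoxy-1,2,3,4-tetrahydronaphthalen-1-yl)-8-methoxynaphthalen-1-yl pivalate (cis/trans mixture) | COc1cccc2c1C(c1ccc(OC(=O)C(C)(C)C)c3c(OC)cccc13)CCC2O | intermediate
13 | racemic 8-methoxy-4-(8-methoxy-4-oxo-1,2,3,4-tetrahydronaphthalen-1-yl)naphthalen-1-yl pivalate | COc1cccc2c1C(c1ccc(OC(=O)C(C)(C)C)c3c(OC)cccc13)CCC2=O | intermediate
14 | 4-[(1S,4S)-4-hydroxy-8-methoxy-1,2,3,4-tetrahydronaphthalen-1-yl]-8-methoxynaphthalen-1-yl pivalate (cis; carbinol carbon S, aryl-bearing carbon S) | COc1cccc2c1[C@H](c1ccc(OC(=O)C(C)(C)C)c3c(OC)cccc13)CC[C@@H]2O | intermediate
15 | 4-[(1S,4S)-4-hydroxy-8-methoxy-1,2,3,4-tetrahydronaphthalen-1-yl]-8-methoxynaphthalen-1-ol | COc1cccc2c1[C@H](c1ccc(O)c3c(OC)cccc13)CC[C@@H]2O | target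

## Step count and least certain steps

Total step count: 10. Longest linear sequence: 10 steps, from 1 to 15; 5 and 7 enter as purchased components.

Step 5 (key step). The most likely failure is poor regiochemical discrimination in the cycloaddition: steric repulsion between the naphthyl group and the methoxy group opposes the electronic preference, and the biaryl twist weakens the polarisation of the furan. Self-reaction of the aryne can also consume 7. The fallback leaves the cycloaddition and makes the C4–C1′ bond by a Friedel–Crafts alkylation. It sets out from 2 and comes back to the route at 13. Purchased 5-methoxy-3,4-dihydronaphthalen-1(2H)-one F1 would be brominated at the benzylic C4 position under radical conditions (NBS, AIBN, PhCF3, reflux) to racemic 4-bromo-5-methoxy-3,4-dihydronaphthalen-1(2H)-one F2. Ionisation of F2 in hexafluoropropan-2-ol, helped by the ortho methoxy group, in the presence of 2 should alkylate the naphthol para to its hydroxyl. This gives racemic 4-(4-hydroxy-5-methoxynaphthalen-1-yl)-5-methoxy-3,4-dihydronaphthalen-1(2H)-one F3, whose pivaloylation (PivCl, Et3N, DMAP) gives 13. This path is regiochemically unambiguous on ring A, but it has its own hazard in the loss of HBr from F2 toward a naphthol.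

Step 7. The most likely failure is loss of a proton from the crowded cation in place of hydride capture, followed by ionisation of the resulting allylic silyl ether and aromatisation. Over-reduction by a second ionisation at C1 is the other risk. The fallback separates elimination and reduction. It sets out from 10 and comes back at 11. Et3SiOTf with 2,6-lutidine in CH2Cl2 at −78 °C should open the bridge with buffered elimination to racemic 8-methoxy-4-[8-methoxy-4-(triethylsilyloxy)-3,4-dihydronaphthalen-1-yl]naphthalen-1-yl pivalate F4. Hydrogenation of its styrene-type double bond with H2 and [Ir(cod)(PCy3)(py)]PF6 (a monovalent iridium catalyst that does not cleave allylic C–O bonds) then gives 11, which is hydrolysed to 12 as in step 7.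

Step 9. The most likely failure is incomplete catalyst control in one of the two enantiomers of 13, where the pseudo-axial naphthyl group at C4 may oppose the catalyst; this would lower the enantiomeric purity of 14. Poor separation of the two diastereomers is the second risk. The fallback replaces the reduction by an enzymatic kinetic resolution. It sets out from 12 and comes back at 14. Candida antarctica lipase B with vinyl acetate in toluene should acylate the alcohols with R configuration at the carbinol carbon. These leave as 4-[(1R,4R)-4-acetoxy-8-methoxy-1,2,3,4-tetrahydronaphthalen-1-yl]-8-methoxynaphthalen-1-yl pivalate F5 and 4-[(1S,4R)-4-acetoxy-8-methoxy-1,2,3,4-tetrahydronaphthalen-1-yl]-8-methoxynaphthalen-1-yl pivalate F6. The two unreacted alcohols with S configuration at the carbinol carbon, cis 14 and its trans epimer at the aryl-bearing carbon, are then separated on silica as in step 9; steps 8 and 9 are not needed on this path.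

Step 4. The most likely failure is protodeboronation of 5 outrunning transmetalation, with partial hydrolysis of the pivalate by the aqueous base as a second risk. The fallback reverses the polarity of the coupling. It sets out from 4 and comes back at 6. Miyaura borylation of 4 (B2pin2, PdCl2(dppf), KOAc, dioxane, 80 °C) should give 8-methoxy-4-(4,4,5,5-tetramethyl-1,3,2-dioxaborolan-2-yl)naphthalen-1-yl pivalate F7, a stable aryl boronate. Suzuki–Miyaura coupling of F7 with purchased 2-bromofuran F8 (Pd(OAc)2, SPhos, K3PO4, THF/H2O) then gives 6.

## Further compounds

F1 | step 5 | 5-methoxy-3,4-dihydronaphthalen-1(2H)-one | COc1cccc2c1CCCC2=O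
F2 | step 5 | racemic 4-bromo-5-methoxy-3,4-dihydronaphthalen-1(2H)-one | COc1cccc2c1C(Br)CCC2=O
F3 | step 5 | racemic 4-(4-hydroxy-5-methoxynaphthalen-1-yl)-5-methoxy-3,4-dihydronaphthalen-1(2H)-one | COc1cccc2c1C(c1ccc(O)c3c(OC)cccc13)CCC2=O
F4 | step 7 | racemic 8-methoxy-4-[8-methoxy-4-(triethylsilyloxy)-3,4-dihydronaphthalen-1-yl]naphthalen-1-yl pivalate | COc1cccc2c1C(c1ccc(OC(=O)C(C)(C)C)c3c(OC)cccc13)=CCC2O[Si](CC)(CC)CC
F5 | step 9 | 4-[(1R,4R)-4-acetoxy-8-methoxy-1,2,3,4-tetrahydronaphthalen-1-yl]-8-methoxynaphthalen-1-yl pivalate | COc1cccc2c1[C@@H](c1ccc(OC(=O)C(C)(C)C)c3c(OC)cccc13)CC[C@H]2OC(C)=O
F6 | step 9 | 4-[(1S,4R)-4-acetoxy-8-methoxy-1,2,3,4-tetrahydronaphthalen-1-yl]-8-methoxynaphthalen-1-yl pivalate | COc1cccc2c1[C@H](c1ccc(OC(=O)C(C)(C)C)c3c(OC)cccc13)CC[C@H]2OC(C)=O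
F7 | step 4 | 8-methoxy-4-(4,4,5,5-tetramethyl-1,3,2-dioxaborolan-2-yl)naphthalen-1-yl pivalate | COc1cccc2c(B3OC(C)(C)C(C)(C)O3)ccc(OC(=O)C(C)(C)C)c12
F8 | step 4 | 2-bromofuran | Brc1ccco1
A1 | alternative 1 | (S)-4-aryl-5-methoxy-1-tetralone with the naphthol as triisopropylsilyl ether | COc1cccc2c1[C@H](c1ccc(O[Si](C(C)C)(C(C)C)C(C)C)c3c(OC)cccc13)CCC2=O
A2 | alternative 1 | (S)-1-bromo-3-methoxy-2-{1-[5-methoxy-4-(triisopropylsilyloxy)naphthalen-1-yl]prop-2-en-1-yl}benzene | COc1cccc(Br)c1[C@H](c1ccc(O[Si](C(C)C)(C(C)C)C(C)C)c2c(OC)cccc12)C=C
A3 | alternative 1 | carbon monoxide | [C-]#[O+]
A4 | alternative 2 | C5 phenol of the bis-silylated tetralol (stereocentres as in the target) | Oc1cccc2c1[C@H](c1ccc(O[Si](C(C)C)(C(C)C)C(C)C)c3c(OC)cccc13)CC[C@@H]2O[Si](C)(C)C(C)(C)C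
A5 | alternative 2 | tert-butyldimethylsilyl ether of 1-(furan-2-yl)-4-[5-methoxy-4-(triisopropylsilyloxy)naphthalen-1-yl]hex-5-yn-1-ol (stereocentres as in the target) | C#C[C@H](c1ccc(O[Si](C(C)C)(C(C)C)C(C)C)c2c(OC)cccc12)CC[C@H](O[Si](C)(C)C(C)(C)C)c1ccco1
A6 | alternative 3 | C1 tert-butyldimethylsilyl ether of the target | COc1cccc2c1[C@H](c1ccc(O)c3c(OC)cccc13)CC[C@@H]2O[Si](C)(C)C(C)(C)C
A7 | alternative 3 | 4-[4-(tert-butyldimethylsilyloxy)-8-methoxy-1,2,3,4-tetrahydronaphthalen-1-yl]-4-(trimethylsilyloxy)cyclohexa-2,5-dien-1-one (stereocentres as in the target) | COc1cccc2c1[C@H](C1(O[Si](C)(C)C)C=CC(=O)C=C1)CC[C@@H]2O[Si](C)(C)C(C)(C)C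
A8 | alternative 3 | 1,1-dimethoxybuta-1,3-diene | COC(OC)=CC=C
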